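**Plan**
- Retrosynthesis: the three methyl esters and the two C–B bonds are unmasked last. The catechol ring (C4a, C5, C6, C7, C8, C8a) shares only the C4a–C8a bond with the carbocycle and carries its two oxygens on the adjacent, equivalent carbons C6 and C7. It is therefore cut at C4a–C8a, C5–C6 and C7–C8 into a 1,7-diyne (terminal alkynes on C4 and C1) and a symmetrical diborylalkyne.
- The enediyne is cut at C3=C4 (olefination with silylpropynal) and at C1–C2 (propargylic alkylation of an aldehyde enamine by a pyronyl propargylic ester). The pyrone goes back to a senecioate and an oxalate.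
- Forward order: pyrone ring, then C1–C2, then C3=C4, then the carbocycle (C1, C2, C3, C4, C4a, C8a) and the benzene ring together in one cyclotrimerisation, then catechol and acids.
- Stereochemistry: C1 from a chiral copper–diphosphine allenylidene and C2 from a chiral prolinol enamine, both in step 6; the (E)-alkene from the olefination. All later steps are neutral or acidic, and the key step creates no stereocentre.

Key step: step 10

Remark: the labels C1–C8a follow the dihydronaphthalene numbering of the target and are used for the same carbons in the open-chain intermediates.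
Assumption: in step 6 and its fallback, the copper catalyst with (R)-Cl-MeO-BIPHEP is taken to give the (S) configuration at C1, by analogy with 1-aryl propargylic esters; if a trial run shows the opposite sense, the (S)-ligand is used instead.

Step 1
Reactants: 1 methyl 3-methylbut-2-enoate; 2 dimethyl oxalate
Product: 4 methyl 4-methyl-2-oxo-2H-pyran-6-carboxylate, via potassium dienolate of dimethyl 2-hydroxy-4-methylhexa-2,4-dienedioate 3 (not isolated)
Conditions: KOMe, THF, 0 °C to rt; then H2SO4, MeOH, reflux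
Reagents that add atoms: none
Why: A vinylogous Claisen condensation at the γ-methyl group of the senecioate dienolate with the non-enolisable oxalate gives the fully conjugated enolate, and acid then equilibrates the diene geometry and closes the six-membered enol lactone with loss of methanol, the classical oxalyl-crotonate route to 2-pyrone-6-carboxylates.

Step 2
Reactants: 4 methyl 4-methyl-2-oxo-2H-pyran-6-carboxylate
Product: 5 methyl 4-formyl-2-oxo-2H-pyran-6-carboxylate
Conditions: SeO2 (1.3 equiv), 1,4-dioxane, 100 °C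
Reagents that add atoms: selenium dioxide, O=[Se]=O
Why: Riley oxidation of the only allylic C–H position, the 4-methyl group activated vinylogously by the lactone carbonyl, should stop at the aldehyde as it does for 4-methylcoumarins.

Step 3
Reactants: 5 methyl 4-formyl-2-oxo-2H-pyran-6-carboxylate; 6 ethynylmagnesium bromide
Product: 8 1-[6-(methoxycarbonyl)-2-oxo-2H-pyran-4-yl]prop-2-yn-1-yl pentafluorobenzoate (racemic), via bromomagnesium propargylic alkoxide 7 (not isolated)
Conditions: HC≡CMgBr (1.05 equiv), THF, −78 °C; then C6F5COCl, −78 to 0 °C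
Reagents that add atoms: pentafluorobenzoyl chloride, O=C(Cl)c1c(F)c(F)c(F)c(F)c1F
Why: Grignard 1,2-addition to the aldehyde, by far the most electrophilic carbonyl at −78 °C, followed by O-acylation of the magnesium alkoxide in the same flask gives the activated propargylic ester, which may be racemic because step 6 is stereoconvergent.

Step 4
Reactants: 9 methyl 2-(diethoxyphosphoryl)acetate; 10 allyl bromide
Product: 11 methyl 2-(diethoxyphosphoryl)pent-4-enoate (racemic)
Conditions: NaH (1.0 equiv), THF, 0 °C to rt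
Reagents that add atoms: none
Why: C-alkylation of the sodium phosphonoacetate anion with a reactive allylic halide is a standard monoalkylation when one equivalent of base is used.

Step 5
Reactants: 11 methyl 2-(diethoxyphosphoryl)pent-4-enoate
Product: 12 methyl 2-(diethoxyphosphoryl)-4-oxobutanoate (racemic)
Conditions: O3, CH2Cl2, −78 °C; then Me2S, −78 °C to rt
Reagents that add atoms: ozone, [O-][O+]=O
Why: Ozonolysis of the terminal alkene with reductive work-up gives the aldehyde without touching the phosphonate or the ester.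

Step 6
Reactants: 8 1-[6-(methoxycarbonyl)-2-oxo-2H-pyran-4-yl]prop-2-yn-1-yl pentafluorobenzoate; 12 methyl 2-(diethoxyphosphoryl)-4-oxobutanoate
Product: 13 methyl (3R,4S)-2-(diethoxyphosphoryl)-3-formyl-4-[6-(methoxycarbonyl)-2-oxo-2H-pyran-4-yl]hex-5-ynoate (both epimers at the phosphonate carbon)
Conditions: CuOTf·½C6H6 (5 mol %), (R)-Cl-MeO-BIPHEP (10 mol %), (S)-α,α-bis[3,5-bis(trifluoromethyl)phenyl]prolinol trimethylsilyl ether (20 mol %), iPr2NEt (1.2 equiv), 12 (2.5 equiv), THF, −20 °C
Reagents that add atoms: none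
Why: In this cooperative copper/enamine propargylic alkylation of an aldehyde, the copper acetylide of 8 loses pentafluorobenzoate to a planar copper allenylidene (so racemic 8 converges) and its γ-carbon C1 is attacked by the (E)-enamine of 12; the diphosphine on copper fixes the face of C1 (S), the prolinol silyl ether shields one enamine face and sets C2 in its usual sense (R by CIP here because of the phosphorus substituent), and the α-branched product no longer forms an enamine, so C2 is kept.

Step 7
Reactants: 13 methyl (3R,4S)-2-(diethoxyphosphoryl)-3-formyl-4-[6-(methoxycarbonyl)-2-oxo-2H-pyran-4-yl]hex-5-ynoate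
Product: 15 dimethyl (3R)-2-(diethoxyphosphoryl)-3-{(1S)-1-[6-(methoxycarbonyl)-2-oxo-2H-pyran-4-yl]prop-2-yn-1-yl}butanedioate, via carboxylic acid 14 (not isolated)
Conditions: NaClO2, NaH2PO4, 2-methyl-2-butene, t-BuOH/H2O, 0 °C; then TMSCHN2, toluene/MeOH, 0 °C
Reagents that add atoms: sodium chlorite, [Na+].[O-]Cl=O; trimethylsilyldiazomethane, C[Si](C)(C)C=[N+]=[N-]
Why: Pinnick oxidation in its weakly acidic buffer followed by neutral diazoalkane esterification converts the aldehyde into the methyl ester without any base that could epimerise C1 or C2.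

Step 8
Reactants: 15 dimethyl (3R)-2-(diethoxyphosphoryl)-3-{(1S)-1-[6-(methoxycarbonyl)-2-oxo-2H-pyran-4-yl]prop-2-yn-1-yl}butanedioate; 16 3-(trimethylsilyl)prop-2-ynal
Product: 17 dimethyl (2S,3E)-2-{(1S)-1-[6-(methoxycarbonyl)-2-oxo-2H-pyran-4-yl]prop-2-yn-1-yl}-3-[3-(trimethylsilyl)prop-2-yn-1-ylidene]butanedioate
Conditions: LiCl (1.5 equiv), DBU (0.95 equiv), MeCN, −20 to 0 °C
Reagents that add atoms: none
Why: Horner–Wadsworth–Emmons olefination of the lithium-chelated phosphonosuccinate (the most acidic C–H, deprotonated by a sub-stoichiometric amine base) with the very electrophilic ynal should give the (E)-alkylidene succinate, alkynyl trans to the C3 ester and cis to C2; C2 is untouched and becomes 2S by CIP only.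

Step 9
Reactants: 17 dimethyl (2S,3E)-2-{(1S)-1-[6-(methoxycarbonyl)-2-oxo-2H-pyran-4-yl]prop-2-yn-1-yl}-3-[3-(trimethylsilyl)prop-2-yn-1-ylidene]butanedioate
Product: 18 dimethyl (2S,3E)-2-{(1S)-1-[6-(methoxycarbonyl)-2-oxo-2H-pyran-4-yl]prop-2-yn-1-yl}-3-(prop-2-yn-1-ylidene)butanedioate
Conditions: AgNO3 (0.2 equiv), acetone/H2O, rt, dark
Reagents that add atoms: none
Why: Silver-catalysed protodesilylation of the alkynylsilane proceeds at neutral pH, so the pyrone ester and the acidic C1–H and C2–H are not exposed to fluoride or alkoxide.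

Step 10
Reactants: 18 dimethyl (2S,3E)-2-{(1S)-1-[6-(methoxycarbonyl)-2-oxo-2H-pyran-4-yl]prop-2-yn-1-yl}-3-(prop-2-yn-1-ylidene)butanedioate; 19 bis(pinacolboryl)acetylene
Product: 20 dimethyl (1R,2S)-1-[6-(methoxycarbonyl)-2-oxo-2H-pyran-4-yl]-6,7-bis(4,4,5,5-tetramethyl-1,3,2-dioxaborolan-2-yl)-1,2-dihydronaphthalene-2,3-dicarboxylate
Conditions: CpCo(CO)2 (20 mol %), 19 (4 equiv), toluene, reflux, visible-light irradiation, 18 added over 8 h by syringe pump
Reagents that add atoms: none
Why: CpCo(CO)2 (monovalent cobalt) sheds CO under heat and light, binds both terminal alkynes of 18 and couples them oxidatively to a cobaltacyclopentadiene (trivalent cobalt), which forms C4a–C8a and, because the alkynes are joined by the four-atom tether C4=C3–C2–C1, closes the six-membered carbocycle in the same event. Coordination and insertion of 19 into a Co–C bond followed by reductive elimination then forms C5–C6 and C7–C8, closes the benzene ring and returns the CpCo fragment. The closest known reaction type is the cobalt-mediated (2+2+2) co-cyclisation of 1,7-diynes with alkynylboronates and other bulky internal alkynes to fused arenes. The carbocycle thus closes by intramolecular alkyne–alkyne oxidative cyclisation on the metal and the arene by intermolecular alkyne insertion and reductive elimination. No stereocentre is made: C1 and C2 stay untouched in the neutral, base-free medium, and the change from (1S) in 18 to (1R) in 20 is a change of CIP priorities only. The step needs cross- over homo-cyclotrimerisation, which is secured by the (E)-alkene holding the C4 alkyne on the side of C2, by the bulky diboryl alkyne that does not trimerise with itself and is used in excess, and by slow addition of 18; regiochemistry is not in question because 19 is symmetrical, so boron ends on C6 and C7.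

Step 11
Reactants: 20 dimethyl (1R,2S)-1-[6-(methoxycarbonyl)-2-oxo-2H-pyran-4-yl]-6,7-bis(4,4,5,5-tetramethyl-1,3,2-dioxaborolan-2-yl)-1,2-dihydronaphthalene-2,3-dicarboxylate
Product: 21 dimethyl (1R,2S)-6,7-dihydroxy-1-[6-(methoxycarbonyl)-2-oxo-2H-pyran-4-yl]-1,2-dihydronaphthalene-2,3-dicarboxylate
Conditions: 30% H2O2, pH 7 phosphate buffer, THF, 0 °C to rt; Na2S2O3 quench, dilute HCl work-up
Reagents that add atoms: hydrogen peroxide, OO
Why: Oxidation of both aryl C–B bonds by hydroperoxide (1,2-aryl shift from boron to oxygen, then hydrolysis of the borate) gives the catechol, and at neutral pH there is neither hydroperoxide anion to epoxidise the acrylate nor base to epimerise C1/C2 or oxidise the catechol further.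

Step 12
Reactants: 21 dimethyl (1R,2S)-6,7-dihydroxy-1-[6-(methoxycarbonyl)-2-oxo-2H-pyran-4-yl]-1,2-dihydronaphthalene-2,3-dicarboxylate
Product: 22 (1R,2S)-1-(6-carboxy-2-oxo-2H-pyran-4-yl)-6,7-dihydroxy-1,2-dihydronaphthalene-2,3-dicarboxylic acid
Conditions: 6 M HCl, 1,4-dioxane, 80 °C, argon
Reagents that add atoms: water, O
Why: Acid-catalysed hydrolysis cleaves the three methyl esters while the 2-pyrone lactone, the catechol and the trans C1/C2 relationship (the thermodynamically preferred one) survive, and exclusion of air prevents aromatisation of the dihydronaphthalene.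

**Compound list**
1 | methyl 3-methylbut-2-enoate | CC(C)=CC(=O)OC | starting material
2 | dimethyl oxalate | COC(=O)C(=O)OC | starting material
3 | potassium dienolate of dimethyl 2-hydroxy-4-methylhexa-2,4-dienedioate | COC(=O)C([O-])=CC(C)=CC(=O)OC.[K+] | intermediate
4 | methyl 4-methyl-2-oxo-2H-pyran-6-carboxylate | Cc1cc(C(=O)OC)oc(=O)c1 | intermediate
5 | methyl 4-formyl-2-oxo-2H-pyran-6-carboxylate | O=Cc1cc(C(=O)OC)oc(=O)c1 | intermediate
6 | ethynylmagnesium bromide | C#C[Mg]Br | starting material
7 | bromomagnesium 1-[6-(methoxycarbonyl)-2-oxo-2H-pyran-4-yl]prop-2-yn-1-olate (racemic) | Br[Mg]OC(C#C)c1cc(C(=O)OC)oc(=O)c1 | intermediate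
8 | 1-[6-(methoxycarbonyl)-2-oxo-2H-pyran-4-yl]prop-2-yn-1-yl pentafluorobenzoate (racemic) | O=C(OC(C#C)c1cc(C(=O)OC)oc(=O)c1)c1c(F)c(F)c(F)c(F)c1F | intermediate
9 | methyl 2-(diethoxyphosphoryl)acetate | CCOP(=O)(CC(=O)OC)OCC | starting material
10 | allyl bromide | C=CCBr | starting material
11 | methyl 2-(diethoxyphosphoryl)pent-4-enoate (racemic) | C=CCC(C(=O)OC)P(=O)(OCC)OCC | intermediate
12 | methyl 2-(diethoxyphosphoryl)-4-oxobutanoate (racemic) | O=CCC(C(=O)OC)P(=O)(OCC)OCC | intermediate
13 | methyl (3R,4S)-2-(diethoxyphosphoryl)-3-formyl-4-[6-(methoxycarbonyl)-2-oxo-2H-pyran-4-yl]hex-5-ynoate (epimers at the phosphonate carbon) | O=C[C@H](C(C(=O)OC)P(=O)(OCC)OCC)[C@@H](C#C)c1cc(C(=O)OC)oc(=O)c1 | intermediate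
14 | (2R,3S)-2-[(diethoxyphosphoryl)(methoxycarbonyl)methyl]-3-[6-(methoxycarbonyl)-2-oxo-2H-pyran-4-yl]pent-4-ynoic acid | OC(=O)[C@H](C(C(=O)OC)P(=O)(OCC)OCC)[C@@H](C#C)c1cc(C(=O)OC)oc(=O)c1 | intermediate
15 | dimethyl (3R)-2-(diethoxyphosphoryl)-3-{(1S)-1-[6-(methoxycarbonyl)-2-oxo-2H-pyran-4-yl]prop-2-yn-1-yl}butanedioate | COC(=O)[C@H](C(C(=O)OC)P(=O)(OCC)OCC)[C@@H](C#C)c1cc(C(=O)OC)oc(=O)c1 | intermediate
16 | 3-(trimethylsilyl)prop-2-ynal | C[Si](C)(C)C#CC=O | starting material
17 | dimethyl (2S,3E)-2-{(1S)-1-[6-(methoxycarbonyl)-2-oxo-2H-pyran-4-yl]prop-2-yn-1-yl}-3-[3-(trimethylsilyl)prop-2-yn-1-ylidene]butanedioate | COC(=O)C(=C/C#C[Si](C)(C)C)/[C@@H](C(=O)OC)[C@@H](C#C)c1cc(C(=O)OC)oc(=O)c1 | intermediate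
18 | dimethyl (2S,3E)-2-{(1S)-1-[6-(methoxycarbonyl)-2-oxo-2H-pyran-4-yl]prop-2-yn-1-yl}-3-(prop-2-yn-1-ylidene)butanedioate | COC(=O)C(=C/C#C)/[C@@H](C(=O)OC)[C@@H](C#C)c1cc(C(=O)OC)oc(=O)c1 | intermediate
19 | bis(pinacolboryl)acetylene | CC1(C)OB(C#CB2OC(C)(C)C(C)(C)O2)OC1(C)C | starting material
20 | dimethyl (1R,2S)-1-[6-(methoxycarbonyl)-2-oxo-2H-pyran-4-yl]-6,7-bis(4,4,5,5-tetramethyl-1,3,2-dioxaborolan-2-yl)-1,2-dihydronaphthalene-2,3-dicarboxylate | COC(=O)C1=Cc2cc(B3OC(C)(C)C(C)(C)O3)c(B3OC(C)(C)C(C)(C)O3)cc2[C@@H](c2cc(C(=O)OC)oc(=O)c2)[C@@H]1C(=O)OC | intermediate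
21 | dimethyl (1R,2S)-6,7-dihydroxy-1-[6-(methoxycarbonyl)-2-oxo-2H-pyran-4-yl]-1,2-dihydronaphthalene-2,3-dicarboxylate | COC(=O)C1=Cc2cc(O)c(O)cc2[C@@H](c2cc(C(=O)OC)oc(=O)c2)[C@@H]1C(=O)OC | intermediate
22 | (1R,2S)-1-(6-carboxy-2-oxo-2H-pyran-4-yl)-6,7-dihydroxy-1,2-dihydronaphthalene-2,3-dicarboxylic acid | O=C(O)C1=Cc2cc(O)c(O)cc2[C@@H](c2cc(C(=O)O)oc(=O)c2)[C@@H]1C(=O)O | target

**Step count**
Total: 12 steps. Longest linear sequence: 10 steps (1, 2, 3, 6, 7, 8, 9, 10, 11, 12); steps 4 and 5 make the aldehyde partner in a side branch.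

**Steps most likely to fail**

1. Step 6. The two catalysts may not act independently: a mismatched pairing, slow ionisation of the electron-poor pyronyl propargylic ester, or N-propargylation of the amine could erode facial control at C2 or stall conversion. The fallback sets out from 12 and 8 and gives up simultaneous control. Aldehyde 12 is condensed with morpholine to methyl (3E)-2-(diethoxyphosphoryl)-4-(morpholin-4-yl)but-3-enoate F1. This preformed enamine is alkylated by 8 with CuOTf·½C6H6 and (R)-Cl-MeO-BIPHEP alone, so that only C1 is catalyst-controlled. Mild acidic hydrolysis should give 13 together with its C2 epimer, methyl (3S,4S)-2-(diethoxyphosphoryl)-3-formyl-4-[6-(methoxycarbonyl)-2-oxo-2H-pyran-4-yl]hex-5-ynoate F2. The two are separated, and F2 is re-equilibrated at the aldehyde α-carbon with pyrrolidinium acetate (C1 is not affected) and recycled. The route is rejoined at 13.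

2. Step 10. The diyne may oligomerise with itself, the bulky diboryl alkyne may fail to insert into the cobaltacycle, or the pyrone diene may capture the cobalt fragment. The fallback sets out from 18 and uses a partner of proven reactivity. Co-cyclisation with bis(trimethylsilyl)acetylene as co-solvent under CpCo(CO)2 and light should give dimethyl (1R,2S)-1-[6-(methoxycarbonyl)-2-oxo-2H-pyran-4-yl]-6,7-bis(trimethylsilyl)-1,2-dihydronaphthalene-2,3-dicarboxylate F3. Ipso-iododesilylation with ICl in CH2Cl2 at 0 °C then gives dimethyl (1R,2S)-6,7-diiodo-1-[6-(methoxycarbonyl)-2-oxo-2H-pyran-4-yl]-1,2-dihydronaphthalene-2,3-dicarboxylate F4. Miyaura borylation (PdCl2(dppf), B2pin2, KOAc, 1,4-dioxane, 80 °C) rejoins the route at 20.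

3. Step 8. The E selectivity may erode with the slim ynal, the amine base may epimerise C2 or move the new alkene into conjugation after olefination, or the phosphonate anion may add to the pyrone in a conjugate sense. The fallback moves the olefination onto an achiral fragment; it sets out from 9, 16 and 8.
 - Phosphonate 9 is alkylated with 2-bromo-1,1-dimethoxyethane (NaH, DMF) to methyl 2-(diethoxyphosphoryl)-4,4-dimethoxybutanoate F5.
 - Horner–Wadsworth–Emmons reaction of F5 with 16 gives methyl (2E)-2-(2,2-dimethoxyethyl)-5-(trimethylsilyl)pent-2-en-4-ynoate F6, whose geometry can be purified at this stage.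
 - Aqueous acid unmasks methyl (2E)-2-(2-oxoethyl)-5-(trimethylsilyl)pent-2-en-4-ynoate F7.
 - With the Cl-MeO-BIPHEP enantiomer chosen for the (4S) product, and otherwise under the copper/amine conditions of step 6, F7 should react through its dienamine at the α-carbon with 8 to give methyl (2E,3S,4S)-3-formyl-4-[6-(methoxycarbonyl)-2-oxo-2H-pyran-4-yl]-2-[3-(trimethylsilyl)prop-2-yn-1-ylidene]hex-5-ynoate F8.
 - Pinnick oxidation and esterification with TMSCHN2 rejoin the route at 17.

**Further compounds**
F1 | step 6 | methyl (3E)-2-(diethoxyphosphoryl)-4-(morpholin-4-yl)but-3-enoate | COC(=O)C(/C=C/N1CCOCC1)P(=O)(OCC)OCC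
F2 | step 6 | methyl (3S,4S)-2-(diethoxyphosphoryl)-3-formyl-4-[6-(methoxycarbonyl)-2-oxo-2H-pyran-4-yl]hex-5-ynoate | O=C[C@@H](C(C(=O)OC)P(=O)(OCC)OCC)[C@@H](C#C)c1cc(C(=O)OC)oc(=O)c1
F3 | step 10 | dimethyl (1R,2S)-1-[6-(methoxycarbonyl)-2-oxo-2H-pyran-4-yl]-6,7-bis(trimethylsilyl)-1,2-dihydronaphthalene-2,3-dicarboxylate | COC(=O)C1=Cc2cc([Si](C)(C)C)c([Si](C)(C)C)cc2[C@@H](c2cc(C(=O)OC)oc(=O)c2)[C@@H]1C(=O)OC
F4 | step 10 | dimethyl (1R,2S)-6,7-diiodo-1-[6-(methoxycarbonyl)-2-oxo-2H-pyran-4-yl]-1,2-dihydronaphthalene-2,3-dicarboxylate | COC(=O)C1=Cc2cc(I)c(I)cc2[C@@H](c2cc(C(=O)OC)oc(=O)c2)[C@@H]1C(=O)OC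
F5 | step 8 | methyl 2-(diethoxyphosphoryl)-4,4-dimethoxybutanoate | COC(=O)C(CC(OC)OC)P(=O)(OCC)OCC
F6 | step 8 | methyl (2E)-2-(2,2-dimethoxyethyl)-5-(trimethylsilyl)pent-2-en-4-ynoate | COC(=O)C(=C/C#C[Si](C)(C)C)/CC(OC)OC
F7 | step 8 | methyl (2E)-2-(2-oxoethyl)-5-(trimethylsilyl)pent-2-en-4-ynoate | COC(=O)C(=C/C#C[Si](C)(C)C)/CC=O
F8 | step 8 | methyl (2E,3S,4S)-3-formyl-4-[6-(methoxycarbonyl)-2-oxo-2H-pyran-4-yl]-2-[3-(trimethylsilyl)prop-2-yn-1-ylidene]hex-5-ynoate | COC(=O)C(=C/C#C[Si](C)(C)C)/[C@@H](C=O)[C@@H](C#C)c1cc(C(=O)OC)oc(=O)c1
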